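The target is cut at the bond between the ether oxygen on quaternary C2 of the naphthalene-1,3,4-trione ring and vinylic C3 of the naphthoquinone ring. That C3 is the β-carbon of the C1=O enone, so a 3-bromoquinone is a vinylogous acyl bromide, and the tertiary α-ketol of the trione half can displace bromide by addition–elimination, joining the halves in one operation without touching the stereocentre. Both partners come from one 2-ethyl-5,6,8-trimethoxy-1,4-naphthoquinone: bromination gives the electrophile, while catalytic asymmetric epoxidation and oxidative opening of the epoxide at its CH carbon give the configurationally fixed (S)-ketol. Global demethylation finishes the synthesis.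

Key step: step 11

Remark on the chemistry (assumption): the ammonium salt of step 9 is taken to be whichever pseudoenantiomer delivers oxygen to the face of 11 that leads to the (2R,3S)-epoxide; it is chosen by trial.

Step 1
Reactants: 1 1,2,4-trimethoxybenzene; 2 butanoyl chloride
Product: 3 1-(2,4,5-trimethoxyphenyl)butan-1-one
Conditions: AlCl3, CH2Cl2, −10 °C to 0 °C
Reagents that add atoms: none
Why: Friedel–Crafts acylation takes place at C5 of 1, para to the 2-methoxy and ortho to the 4-methoxy group, and the low temperature should prevent AlCl3 from cleaving the methoxy group ortho to the new ketone.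

Step 2
Reactants: 3 1-(2,4,5-trimethoxyphenyl)butan-1-one; 4 ethyl bromoacetate
Product: 5 ethyl 3-(2,4,5-trimethoxybenzoyl)pentanoate (racemic)
Conditions: LiN(SiMe3)2, THF, −78 °C; then 4, −78 °C to 0 °C
Reagents that add atoms: none
Why: Enolate alkylation of the aryl propyl ketone with a reactive α-bromo ester should occur at carbon; the new stereocentre forms racemic and is erased later as an sp2 carbon.

Step 3
Reactants: 5 ethyl 3-(2,4,5-trimethoxybenzoyl)pentanoate
Product: 6 ethyl 3-(2,4,5-trimethoxybenzyl)pentanoate (racemic)
Conditions: Et3SiH, CF3CO2H, rt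
Reagents that add atoms: none
Why: Ionic hydrogenation reduces the electron-rich aryl ketone through a stabilised trimethoxybenzyl cation to the methylene group and leaves the ester untouched.

Step 4
Reactants: 6 ethyl 3-(2,4,5-trimethoxybenzyl)pentanoate
Product: 7 3-(2,4,5-trimethoxybenzyl)pentanoic acid (racemic)
Conditions: LiOH, THF/MeOH/H2O, rt; then aq. HCl
Reagents that add atoms: lithium hydroxide [Li+].[OH-]
Why: Ordinary ester saponification, with no other base-sensitive group in 6.

Step 5
Reactants: 7 3-(2,4,5-trimethoxybenzyl)pentanoic acid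
Product: 8 3-ethyl-5,7,8-trimethoxy-3,4-dihydronaphthalen-1(2H)-one (racemic)
Conditions: (CF3CO)2O, CF3CO2H, CH2Cl2, 0 °C to rt
Reagents that add atoms: none
Why: Intramolecular Friedel–Crafts acylation under anhydride activation closes the six-membered ring at the only unsubstituted position ortho to the side chain, which is also ortho to a methoxy group.

Step 6
Reactants: 8 3-ethyl-5,7,8-trimethoxy-3,4-dihydronaphthalen-1(2H)-one
Product: 10 3-ethyl-5,7,8-trimethoxynaphthalen-1-ol, via 2-bromotetralone 9 (not isolated)
Conditions: PhNMe3Br3, THF, 0 °C to rt; then LiBr, Li2CO3, DMF, 120 °C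
Reagents that add atoms: none
Why: The tribromide salt brominates the ketone α-carbon C2 in preference to the arene, and dehydrobromination followed by tautomerisation aromatises the ring to the 1-naphthol, which is used at once because it is air-sensitive.

Step 7
Reactants: 10 3-ethyl-5,7,8-trimethoxynaphthalen-1-ol
Product: 11 2-ethyl-5,6,8-trimethoxy-1,4-naphthoquinone
Conditions: K2[ON(SO3)2], KH2PO4, H2O/acetone, 0 °C to rt
Reagents that add atoms: dipotassium nitrosodisulfonate [K+].[K+].[O]N(S(=O)(=O)[O-])S(=O)(=O)[O-]
Why: Teuber oxidation, in which the nitroxyl radical oxidises the free phenol and delivers oxygen to the unsubstituted para position C4, should give the 1,4-quinone without touching the methyl ethers.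

Step 8
Reactants: 11 2-ethyl-5,6,8-trimethoxy-1,4-naphthoquinone
Product: 13 3-bromo-2-ethyl-5,6,8-trimethoxy-1,4-naphthoquinone, via dibromide 12 (not isolated)
Conditions: Br2, CH2Cl2, 0 °C; then Et3N, 0 °C to rt
Reagents that add atoms: bromine BrBr
Why: Bromine adds across the quinone double bond faster than it substitutes the acyl-deactivated arene, and the amine then removes the acidic C3–H with loss of the tertiary bromide (addition–dehydrobromination), leaving bromine on the former CH carbon.

Step 9
Reactants: 11 2-ethyl-5,6,8-trimethoxy-1,4-naphthoquinone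
Product: 14 (2R,3S)-2,3-epoxy-2-ethyl-5,6,8-trimethoxy-2,3-dihydro-1,4-naphthoquinone
Conditions: N-(9-anthracenylmethyl)quininium or N-(9-anthracenylmethyl)quinidinium chloride (10 mol %, the pseudoenantiomer that gives 2R,3S), aq. NaOCl, toluene, −10 °C
Reagents that add atoms: sodium hypochlorite [Na+].[O-]Cl
Why: Weitz–Scheffer nucleophilic epoxidation under chiral phase-transfer catalysis, in which hypochlorite ion-paired with the chiral ammonium cation adds to C3 on one face and the resulting enolate closes onto oxygen, so the catalyst sets both centres of the cis-epoxide, including the ethyl-bearing C2 as R.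

Step 10
Reactants: 14 (2R,3S)-2,3-epoxy-2-ethyl-5,6,8-trimethoxy-2,3-dihydro-1,4-naphthoquinone
Product: 16 (S)-2-ethyl-2-hydroxy-5,6,8-trimethoxynaphthalene-1,3,4(2H)-trione, via alkoxysulfonium triflate 15 (not isolated)
Conditions: Me2SO, CF3SO3H, CH2Cl2, 0 °C to rt; then iPr2NEt, −20 °C to 0 °C; non-aqueous work-up
Reagents that add atoms: dimethyl sulfoxide CS(C)=O
Why: Proposed new method: after protonation of the epoxide, DMSO should attack the secondary C3 (α to C4=O, SN2 with inversion) and not the tertiary C2, whose ionisation is disfavoured next to a carbonyl, giving salt 15, which on deprotonation loses Me2S to form the C3 ketone, so the C2–O bond is never broken and C2 keeps its configuration (the descriptor changes from R to S through priorities only); the closest known reaction type is the acid-promoted DMSO opening of simple epoxides to β-hydroxyalkoxysulfonium salts and their base-induced collapse to α-ketols (Kornblum- or Swern-type oxidation).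

Step 11
Reactants: 13 3-bromo-2-ethyl-5,6,8-trimethoxy-1,4-naphthoquinone; 16 (S)-2-ethyl-2-hydroxy-5,6,8-trimethoxynaphthalene-1,3,4(2H)-trione
Product: 17 (S)-2-ethyl-2-[(3-ethyl-5,7,8-trimethoxy-1,4-dioxo-1,4-dihydronaphthalen-2-yl)oxy]-5,6,8-trimethoxynaphthalene-1,3,4(2H)-trione
Conditions: Cs2CO3, 4 Å molecular sieves, MeCN, −20 °C to rt, dark; 16 dried azeotropically, 13 in excess
Reagents that add atoms: none
Why: Cs2CO3 reversibly forms the tertiary alkoxide of 16, which adds to C3 of 13, the bromine-bearing β-carbon of the C1=O enone, to give a quinone enolate that expels bromide and restores the quinone, so the O–C3 bond is made by addition–elimination. The closest known reaction type is the alkoxy- or aryloxy-dehalogenation of 2-halo-1,4-naphthoquinones. No ring is closed and no stereocentre is created; the quaternary carbon of 16 keeps its C–O bond, has no α-hydrogen, and should pass into 17 with unchanged configuration. The step needs O-attack at C3 in preference to carbonyl addition or attack at the ethyl-bearing carbon, and this is secured because only the adduct at C3 can collapse irreversibly by losing bromide. It also needs the alkoxide to be trapped before it undergoes an α-ketol acyl shift or benzilic-type ring contraction, which is addressed by anhydrous, hydroxide-free conditions, low temperature and an excess of 13 at high concentration.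

Step 12
Reactants: 17 hexa-O-methyl ether of the target
Product: 18 CNP0325426.1, (S)-2-ethyl-2-[(3-ethyl-5,7,8-trihydroxy-1,4-dioxo-1,4-dihydronaphthalen-2-yl)oxy]-5,6,8-trihydroxynaphthalene-1,3,4(2H)-trione
Conditions: BBr3 (excess), CH2Cl2, −78 °C to 0 °C; then H2O
Reagents that add atoms: none
Why: Lewis-acid ether cleavage, in which boron coordinates each methoxy oxygen (the four peri groups assisted by chelation to the neighbouring carbonyl) and bromide removes methyl by SN2, while the linking ether should survive because its quaternary carbon, flanked by two carbonyls, can neither ionise nor undergo SN2; the stereocentre is not involved.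

Compound list
1 | 1,2,4-trimethoxybenzene | COc1ccc(OC)c(OC)c1 | starting material
2 | butanoyl chloride | CCCC(Cl)=O | starting material
3 | 1-(2,4,5-trimethoxyphenyl)butan-1-one | CCCC(=O)c1cc(OC)c(OC)cc1OC | intermediate
4 | ethyl bromoacetate | CCOC(=O)CBr | starting material
5 | ethyl 3-(2,4,5-trimethoxybenzoyl)pentanoate (racemic) | CCOC(=O)CC(CC)C(=O)c1cc(OC)c(OC)cc1OC | intermediate
6 | ethyl 3-(2,4,5-trimethoxybenzyl)pentanoate (racemic) | CCOC(=O)CC(CC)Cc1cc(OC)c(OC)cc1OC | intermediate
7 | 3-(2,4,5-trimethoxybenzyl)pentanoic acid (racemic) | CCC(CC(=O)O)Cc1cc(OC)c(OC)cc1OC | intermediate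
8 | 3-ethyl-5,7,8-trimethoxy-3,4-dihydronaphthalen-1(2H)-one (racemic) | CCC1CC(=O)c2c(OC)c(OC)cc(OC)c2C1 | intermediate
9 | 2-bromo-3-ethyl-5,7,8-trimethoxy-3,4-dihydronaphthalen-1(2H)-one (diastereomer mixture, not isolated) | CCC1Cc2c(OC)cc(OC)c(OC)c2C(=O)C1Br | intermediate
10 | 3-ethyl-5,7,8-trimethoxynaphthalen-1-ol | CCc1cc(O)c2c(OC)c(OC)cc(OC)c2c1 | intermediate
11 | 2-ethyl-5,6,8-trimethoxy-1,4-naphthoquinone | CCC1=CC(=O)c2c(OC)c(OC)cc(OC)c2C1=O | intermediate
12 | 2,3-dibromo-2-ethyl-5,6,8-trimethoxy-2,3-dihydro-1,4-naphthoquinone (not isolated) | CCC1(Br)C(Br)C(=O)c2c(OC)c(OC)cc(OC)c2C1=O | intermediate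
13 | 3-bromo-2-ethyl-5,6,8-trimethoxy-1,4-naphthoquinone | CCC1=C(Br)C(=O)c2c(OC)c(OC)cc(OC)c2C1=O | intermediate
14 | (2R,3S)-2,3-epoxy-2-ethyl-5,6,8-trimethoxy-2,3-dihydro-1,4-naphthoquinone | O1[C@]2(CC)[C@H]1C(=O)c3c(OC)c(OC)cc(OC)c3C2=O | intermediate
15 | (2R,3R)-3-(dimethylsulfoniooxy)-2-ethyl-2-hydroxy-5,6,8-trimethoxy-2,3-dihydro-1,4-naphthoquinone trifluoromethanesulfonate (not isolated) | C[S+](C)O[C@H]1C(=O)c2c(OC)c(OC)cc(OC)c2C(=O)[C@@]1(O)CC.[O-]S(=O)(=O)C(F)(F)F | intermediate
16 | (S)-2-ethyl-2-hydroxy-5,6,8-trimethoxynaphthalene-1,3,4(2H)-trione | O[C@]1(CC)C(=O)C(=O)c2c(OC)c(OC)cc(OC)c2C1=O | intermediate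
17 | hexa-O-methyl ether of the target, (S)-2-ethyl-2-[(3-ethyl-5,7,8-trimethoxy-1,4-dioxo-1,4-dihydronaphthalen-2-yl)oxy]-5,6,8-trimethoxynaphthalene-1,3,4(2H)-trione | CCC1=C(O[C@]2(CC)C(=O)C(=O)c3c(OC)c(OC)cc(OC)c3C2=O)C(=O)c2c(OC)c(OC)cc(OC)c2C1=O | intermediate
18 | CNP0325426.1 | CCC1=C(O[C@]2(CC)C(=O)C(=O)c3c(O)c(O)cc(O)c3C2=O)C(=O)c2c(O)c(O)cc(O)c2C1=O | target

Total step count: 12. Longest linear sequence: 11 steps (steps 1 to 7, then 9 to 12); step 8 is the one-step branch to the bromoquinone.

Steps most likely to fail

Step 10 (proposed new method). The deactivated epoxide may resist attack by DMSO, or enolisation at C3 under the acid or the amine may break the C2–O bond and isomerise 14 to the achiral hydroxyquinone, which erases the stereocentre. The fallback uses known chemistry and sets out from tetralone 8. Autoxidation with KOtBu and O2 in tBuOH, the standard conversion of 1-tetralones into 2-hydroxy-1,4-naphthoquinones, should give 2-ethyl-3-hydroxy-5,6,8-trimethoxy-1,4-naphthoquinone F1. Hydroxylation of its enolised 1,3-dicarbonyl unit at the ethyl-bearing carbon with dimethyldioxirane in acetone at 0 °C should give racemic 2-ethyl-2-hydroxy-5,6,8-trimethoxynaphthalene-1,3,4(2H)-trione F2. The enantiomers would be separated by preparative HPLC on a chiral stationary phase, and the (S)-enantiomer comes back to the route at 16.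

Step 11. The tertiary alkoxide may undergo acyl shift or ring contraction faster than it is captured, the addition may revert before bromide is lost, or the base may tautomerise 13 to a quinone methide through its ethyl group. The fallback sets out from tetralone 8 through hydroxyquinone F1, prepared as in the fallback above. One-electron oxidation with PbO2 in AcOH, the known dehydrodimerisation of 3-alkyl-2-hydroxy-1,4-naphthoquinones in which the oxygen of one radical bonds to the alkyl-bearing carbon of the other, should give the racemic hexamethyl ether F3. Separation of the enantiomers by preparative chiral-phase HPLC comes back to the route at 17.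

Step 9. Facial selectivity may be poor because two peri-methoxy groups flank the quinone carbonyls and alter the ion pairing with the catalyst, and base may partly isomerise the epoxide during the reaction; in the main route 14 is to be recrystallised to enantiopurity before step 10. The fallback sets out from quinone 11. Uncatalysed Weitz–Scheffer epoxidation with H2O2 and Na2CO3 in aqueous EtOH should give the racemic 2,3-epoxy-2-ethyl-5,6,8-trimethoxy-2,3-dihydro-1,4-naphthoquinone F4, which would be resolved by preparative chromatography on a chiral stationary phase; the (2R,3S)-enantiomer comes back to the route at 14.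

Further compounds
F1 | step 10 | 2-ethyl-3-hydroxy-5,6,8-trimethoxy-1,4-naphthoquinone | CCC1=C(O)C(=O)c2c(OC)c(OC)cc(OC)c2C1=O
F2 | step 10 | racemic 2-ethyl-2-hydroxy-5,6,8-trimethoxynaphthalene-1,3,4(2H)-trione | CCC1(O)C(=O)C(=O)c2c(OC)c(OC)cc(OC)c2C1=O
F3 | step 11 | racemic hexa-O-methyl ether of the target | CCC1=C(OC2(CC)C(=O)C(=O)c3c(OC)c(OC)cc(OC)c3C2=O)C(=O)c2c(OC)c(OC)cc(OC)c2C1=O
F4 | step 9 | racemic 2,3-epoxy-2-ethyl-5,6,8-trimethoxy-2,3-dihydro-1,4-naphthoquinone | CCC12OC1C(=O)c1c(OC)c(OC)cc(OC)c1C2=O
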